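**Retrosynthetic overview**

1. Numbering of each carbocycle (ring A, ring B): C2 is bound to the methine CH, C1 and C3 are oxygenated, C4 and C6 are CMe2, and C5 is the isolated ketone. Last disconnection: the enol oxygens on C1 of ring A and C1 of ring B are merged into the single oxygen of a temporary 4H-pyran ring that is not in the target. This takes watsonianone A back to 9-isobutyl-octamethylxanthene-1,3,6,8-tetraone plus water.
2. Key disconnection: C2–C3 and C5–C6 are cut in both carbocycles at once (twofold [3+3], four C–C bonds). This leaves 2,6-diisopropyl-4-isobutyl-4H-pyran and two molecules of dimethylmalonyl dichloride.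
3. Enabling feature: the spine C1–C2–CH(iBu)–C2–C1 joining rings A and B is mirror-symmetric and holds the two C1 oxygens in a 1,5-relationship, so one oxygen can lock both arms as a cyclic bis-enol ether. Each ring is the sum of an isopropyl ketone arm (C6–C1–C2) and a C3–C4(Me2)–C5 unit, whose quaternary C4 makes it a non-enolisable, symmetric 1,3-bis-acyl donor.
4. The pyran goes back to 2,8-dimethyl-5-isobutylnonane-3,7-dione (cyclodehydration), then to the bis-Weinreb amide plus iPrMgCl, then to 3-isobutylglutaric acid.
5. Ring order: pyran ring (step 3), then rings A and B in one flask (step 4), then opening of the pyran ring (step 5).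

Key step: step 4

Remark: the target has no stereocentre, because the methine carbon bears two constitutionally identical, tautomerically equivalent rings; enol tautomers are therefore treated as one compound and no step has to control configuration.

**Step 1**
Reactants: 1 3-isobutylglutaric acid
Product: 3 bis-Weinreb amide N1,N5-dimethoxy-N1,N5-dimethyl-3-isobutylpentanediamide, via bis(acylimidazole) 2 (not isolated)
Conditions: 1,1'-carbonyldiimidazole (2.3 equiv), CH2Cl2, rt until gas evolution ends; then MeNH(OMe)·HCl (2.6 equiv), rt
Reagents that add atoms: 1,1'-carbonyldiimidazole, O=C(n1ccnc1)n1ccnc1 (imidazolyl groups of 2); N,O-dimethylhydroxylamine hydrochloride, CNOC.Cl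
Why: Amide formation through the acyl imidazolide is a standard route to Weinreb amides, the released imidazole takes up the HCl of the amine salt, and no stereocentre is involved because C3 bears two identical arms.

**Step 2**
Reactants: 3 bis-Weinreb amide
Product: 5 2,8-dimethyl-5-isobutylnonane-3,7-dione, via bis(chloromagnesium) tetrahedral adduct 4 (not isolated)
Conditions: iPrMgCl (3 equiv), THF, −10 °C → rt; then dilute aq. HCl, 0 °C
Reagents that add atoms: isopropylmagnesium chloride, CC(C)[Mg]Cl
Why: Weinreb ketone synthesis, in which the chelated adduct 4 survives until the acidic quench so that each amide takes up exactly one isopropyl group, and the two hemiaminal stereocentres of 4 are lost again on collapse to the ketones.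

**Step 3**
Reactants: 5 2,8-dimethyl-5-isobutylnonane-3,7-dione
Product: 6 2,6-diisopropyl-4-isobutyl-4H-pyran
Conditions: TsOH·H2O (3 mol %), toluene, reflux, Dean–Stark trap, Ar; filtration through basic Al2O3, distillation, storage under Ar
Reagents that add atoms: none
Why: Acid-catalysed cyclodehydration of a 1,5-diketone (enol oxygen adds to the second carbonyl, the cyclic hemiketal loses water, azeotropic removal drives it) is the classical route to 4H-pyrans, the only competing aldol closure would have to join a tertiary isopropyl carbon to a hindered isopropyl ketone, and C4 bears two identical ring arms and is no stereocentre.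

**Step 4**
Reactants: 6 2,6-diisopropyl-4-isobutyl-4H-pyran; 7 dimethylmalonyl dichloride (two molecules enter the product)
Product: 9 xanthenetetraone 9-isobutyl-2,2,4,4,5,5,7,7-octamethyl-4,5-dihydro-1H-xanthene-1,3,6,8(2H,7H,9H)-tetraone, via mono-annulated chromenedione 8 (not isolated)
Conditions: 7 (2.5 equiv), TMSOTf (20 mol %), ClCH2CH2Cl, −20 °C, slow addition of 6; then → 70 °C under an Ar sweep
Reagents that add atoms: none
Why: Proposed new method: the TMSOTf-activated acid chloride C-acylates enol-ether carbon C3 of 6, the resulting 3-acyl-4H-pyran (a vinylogous ester) is O-protonated by the released acid and loses the methine proton of the neighbouring isopropyl group, the exocyclic isopropylidene dienol attacks the second COCl group to close ring A of 8, and the same sequence on the C5 side closes ring B (new bonds in 9: C9a–C1 and C3–C4, C8a–C8 and C6–C5). The closest known reaction type is the Effenberger cyclization, in which malonyl dichloride joins the α and α' carbons of a ketone alkyl or silyl enol ether into a cyclohexane-1,3,5-trione unit, and the bond from a tertiary enol carbon to an α-quaternary acyl group has its analogy in the Lewis-acid isomerisation of the β-lactone dimer of dimethylketene to tetramethylcyclobutane-1,3-dione; new are the 2,2-disubstituted dichloride (no ketene pathway, hence the catalyst), the divinyl-ether nucleophile and the double use in one flask. Each carbocycle closes in the 6-(enolendo)-exo-trig mode and ends ortho-fused to the pyran ring. No stereocentre remains, because C9 of 9 carries two identical halves and the single stereocentre of racemic 8 vanishes in the second annulation. The step needs C- rather than O-acylation, closure within one arm rather than across the arms, and acylation faster than hydride loss from C4: the only oxygen of 6 is bound to two vinyl carbons and cannot end in an enol lactone, each ring double bond holds acyl chain and isopropyl group cis on adjacent carbons whereas a C3-to-C5 bridge (the six-membered closure open to the free diketone 5) would need a bridgehead alkene in a bicyclo[3.3.1]nonene, and slow addition of 6 to excess 7 in the cold turns it at once into the electron-poor, much less hydridic acylpyran. The quaternary carbon of 7 rules out ketene formation, aromatisation and over-enolisation, the symmetry of 7 makes either order of the two acylations productive, and decarbonylation of the activated acyl group is disfavoured since it would leave an α-acyl carbocation.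

**Step 5**
Reactants: 9 xanthenetetraone
Product: 11 watsonianone A, via disodium bis-enolate 10 (not isolated)
Conditions: NaOH (aq, 6 equiv), 1,4-dioxane, 70 °C; then dilute aq. HCl, 0 °C, to pH 2
Reagents that add atoms: sodium hydroxide, [Na+].[OH-]
Why: Saponification of a doubly vinylogous anhydride by conjugate addition–elimination, in which hydroxide adds to C4a, the stabilised triketone enolate of the other ring leaves, formation of bis-enolate 10 makes the opening irreversible, and cold acidification should give the achiral target without recyclisation.

**Compound list**

1 | 3-isobutylglutaric acid, 3-(2-methylpropyl)pentanedioic acid | CC(C)CC(CC(=O)O)CC(=O)O | starting material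
2 | 3-isobutylglutaryl bis(imidazolide) | CC(C)CC(CC(=O)n1ccnc1)CC(=O)n1ccnc1 | intermediate
3 | N1,N5-dimethoxy-N1,N5-dimethyl-3-isobutylpentanediamide (bis-Weinreb amide) | CC(C)CC(CC(=O)N(C)OC)CC(=O)N(C)OC | intermediate
4 | bis(chloromagnesium alkoxide) of the double isopropyl adduct of 3 (mixture of diastereomers) | CC(C)CC(CC(O[Mg]Cl)(C(C)C)N(C)OC)CC(O[Mg]Cl)(C(C)C)N(C)OC | intermediate
5 | 2,8-dimethyl-5-isobutylnonane-3,7-dione | CC(C)CC(CC(=O)C(C)C)CC(=O)C(C)C | intermediate
6 | 2,6-diisopropyl-4-isobutyl-4H-pyran | CC(C)CC1C=C(C(C)C)OC(C(C)C)=C1 | intermediate
7 | dimethylmalonyl dichloride, 2,2-dimethylpropanedioyl dichloride | CC(C)(C(=O)Cl)C(=O)Cl | starting material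
8 | 4-isobutyl-2-isopropyl-6,6,8,8-tetramethyl-4H-chromene-5,7(6H,8H)-dione (racemic) | CC(C)CC1C=C(C(C)C)OC2=C1C(=O)C(C)(C)C(=O)C2(C)C | intermediate
9 | 9-isobutyl-2,2,4,4,5,5,7,7-octamethyl-4,5-dihydro-1H-xanthene-1,3,6,8(2H,7H,9H)-tetraone (achiral) | CC(C)CC1C2=C(OC3=C1C(=O)C(C)(C)C(=O)C3(C)C)C(C)(C)C(=O)C(C)(C)C2=O | intermediate
10 | disodium bis-enolate of watsonianone A | CC(C)CC(C1=C([O-])C(C)(C)C(=O)C(C)(C)C1=O)C1=C([O-])C(C)(C)C(=O)C(C)(C)C1=O.[Na+].[Na+] | intermediate
11 | watsonianone A (achiral) | CC(C)CC(C1=C(O)C(C)(C)C(=O)C(C)(C)C1=O)C1=C(O)C(C)(C)C(=O)C(C)(C)C1=O | target

**Step count and risks**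

Total step count: 5. Longest linear sequence: 5 steps (1 → 3 → 5 → 6 → 9 → 11).

Steps most likely to fail:

1. **Step 4 (proposed new method).**
   - Possible failure: hydride loss from C4 with aromatisation of the pyran ring, acid-induced opening of the enol ethers, or stalling after the first acylation because the remaining enol ether is deactivated and the hindered closure is slow.
   - Fallback (known chemistry, anionic and stepwise, no temporary ring): it sets out from 5 and comes back to the route at 11. Both CH2 groups of 5 are deprotonated kinetically (LiN(iPr)2, THF, −78 °C). The bis-enolate is added to methyl 3-chloro-2,2-dimethyl-3-oxopropanoate. The second acyl group of this dielectrophile is only a hindered methyl ester, so it cannot bridge the two arms in the cold. This should give dimethyl 4,6-diisobutyryl-5-isobutyl-2,2,8,8-tetramethyl-3,7-dioxononanedioate F1. Excess LiN(iPr)2 or KN(SiMe3)2 (THF, 0 °C → rt) should then deprotonate each 1,3-diketone unit a second time, at its isopropyl methine. Each dianion closes by Dieckmann-type acylation on its own ester, and acidic work-up leads to 11. C-acylation of lithium enolates by acid chlorides and acylation of 1,3-diketone dianions by esters are both established reaction types.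

2. **Step 3.**
   - Possible failure: competition by intramolecular aldol closure in hot acid, acid-induced disproportionation of the product, or hydrolysis and air oxidation during handling.
   - Fallback: it sets out from 5 and comes back at 6. The diketone is first stored as its cyclic bis-ketal 2,6-dimethoxy-2,6-diisopropyl-4-isobutyloxane F2 (MeOH, camphorsulfonic acid cat., 3 Å molecular sieves, rt). Both enol-ether double bonds are then made by loss of the two methoxy groups with TMSOTf/iPr2NEt (CH2Cl2, −20 °C → rt). These conditions are basic and non-equilibrating, and no hot acid is present.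

3. **Step 5.**
   - Possible failure: slow attack at the shielded carbons C4a and C10a, with competing retro-Claisen cleavage of the non-enolisable 1,3-diketone units or retro-Michael fragmentation at the methine on long heating in aqueous base.
   - Fallback: it sets out from 9 and comes back at 11. The pyran ring is opened in aprotic medium by the poorly solvated alkoxide KOCH2Ph (THF, 0 °C, mild acidic work-up) to watsonianone A mono(benzyl enol ether) F3. The benzyl group is then removed under neutral conditions by hydrogenolysis (H2, Pd/C, EtOAc, rt), so the last bond to be broken is O–CH2Ph and not O–C(sp2).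

**Further compounds**

F1 | step 4 | dimethyl 4,6-diisobutyryl-5-isobutyl-2,2,8,8-tetramethyl-3,7-dioxononanedioate (mixture of epimerisable diastereomers) | COC(=O)C(C)(C)C(=O)C(C(=O)C(C)C)C(CC(C)C)C(C(=O)C(C)C)C(=O)C(C)(C)C(=O)OC
F2 | step 3 | 2,6-dimethoxy-2,6-diisopropyl-4-isobutyloxane (mixture of diastereomers) | CC(C)CC1CC(OC)(C(C)C)OC(OC)(C(C)C)C1
F3 | step 5 | watsonianone A mono(benzyl enol ether) (racemic) | CC(C)CC(C1=C(OCc2ccccc2)C(C)(C)C(=O)C(C)(C)C1=O)C1=C(O)C(C)(C)C(=O)C(C)(C)C1=O
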